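**Retrosynthetic overview**
1. The last operation is a four-fold O-demethylation of 1,14-bis(3,5-dimethoxyphenyl)tetradecane, which already holds all 26 skeletal carbons.
2. The key disconnection is the C5–C6 CH2–CH2 bond of the chain. It is made by a Ni-electrocatalytic doubly decarboxylative C(sp3)–C(sp3) cross-coupling of the N-hydroxyphthalimide esters of 6-(3,5-dimethoxyphenyl)hexanoic acid and 10-(3,5-dimethoxyphenyl)decanoic acid. Each CO2 is a traceless activating group, and 5 + 9 = 14.
3. The enabling feature is that C5 and C6 are unhindered, unfunctionalised methylene carbons of the unbranched C1–C14 tether, five and nine carbons from their benzene rings. Both halves are therefore plain primary alkyl radicals with no stereocentre, no β-heteroatom and no fast cyclisation channel, and the electron-rich rings are inert to cathodic conditions.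
4. Each acid comes in one flask from 1-bromo-3,5-dimethoxybenzene and a terminal alkenoate by hydroboration, B-alkyl Suzuki–Miyaura coupling and saponification.
5. No ring is formed. Both benzene rings are bought with their 1,3,5-pattern in place.

Key step: step 5

Remark: the target has no stereocentre and no stereogenic double bond, so it is achiral and no enantio- or diastereocontrol is needed. Compounds 1, 2 and 6 are taken as catalogue compounds.

**Step 1**
Reactants: 1 methyl hex-5-enoate; 2 1-bromo-3,5-dimethoxybenzene
Product: 5 6-(3,5-dimethoxyphenyl)hexanoic acid, via B-alkyl-9-BBN ester 3 (not isolated), via methyl ester 4 (not isolated)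
Conditions: 9-BBN-H (1.1 equiv), THF, 0 °C to rt; then 2, PdCl2(dppf) (3 mol %), 3 M aq NaOH, THF, 65 °C; then MeOH, further aq NaOH, 50 °C; 1 M HCl
Reagents that add atoms: 9-BBN-H, B1C2CCCC1CCC2 (its boron and ring carbons are held only in 3); sodium hydroxide, [Na+].[OH-] (oxygen of the acid OH)
Why: Anti-Markovnikov hydroboration of the terminal alkene with 9-BBN-H spares the ester, the B-alkyl Suzuki–Miyaura coupling of a primary alkyl-9-BBN with an aryl bromide under PdCl2(dppf)/aq NaOH is standard, and the same hydroxide then saponifies the methyl ester in the flask; no stereocentre is formed.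

**Step 2**
Reactants: 6 methyl dec-9-enoate; 2 1-bromo-3,5-dimethoxybenzene
Product: 9 10-(3,5-dimethoxyphenyl)decanoic acid, via B-alkyl-9-BBN ester 7 (not isolated), via methyl ester 8 (not isolated)
Conditions: 9-BBN-H (1.1 equiv), THF, 0 °C to rt; then 2, PdCl2(dppf) (3 mol %), 3 M aq NaOH, THF, 65 °C; then MeOH, further aq NaOH, 50 °C; 1 M HCl
Reagents that add atoms: 9-BBN-H, B1C2CCCC1CCC2 (its boron and ring carbons are held only in 7); sodium hydroxide, [Na+].[OH-] (oxygen of the acid OH)
Why: The same hydroboration, B-alkyl Suzuki–Miyaura coupling and saponification sequence as in step 1 is applied to the C10 homologue, whose remote ester and terminal alkene behave independently; no stereocentre is formed.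

**Step 3**
Reactants: 5 6-(3,5-dimethoxyphenyl)hexanoic acid
Product: 10 1,3-dioxoisoindolin-2-yl 6-(3,5-dimethoxyphenyl)hexanoate
Conditions: N-hydroxyphthalimide (1.05 equiv), DIC (1.1 equiv), DMAP (10 mol %), CH2Cl2, rt
Reagents that add atoms: N-hydroxyphthalimide, O=C1c2ccccc2C(=O)N1O
Why: Carbodiimide-mediated (Steglich-type) esterification of an unhindered primary acid with N-hydroxyphthalimide is the standard entry to bench-stable redox-active esters and does not touch the aryl methyl ethers.

**Step 4**
Reactants: 9 10-(3,5-dimethoxyphenyl)decanoic acid
Product: 11 1,3-dioxoisoindolin-2-yl 10-(3,5-dimethoxyphenyl)decanoate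
Conditions: N-hydroxyphthalimide (1.05 equiv), DIC (1.1 equiv), DMAP (10 mol %), CH2Cl2, rt
Reagents that add atoms: N-hydroxyphthalimide, O=C1c2ccccc2C(=O)N1O
Why: The same Steglich-type esterification as in step 3 should activate the C10 acid as its redox-active ester without side reactions at the saturated chain or the aryl ethers.

**Step 5**
Reactants: 10 1,3-dioxoisoindolin-2-yl 6-(3,5-dimethoxyphenyl)hexanoate; 11 1,3-dioxoisoindolin-2-yl 10-(3,5-dimethoxyphenyl)decanoate
Product: 12 1,14-bis(3,5-dimethoxyphenyl)tetradecane
Conditions: 10 (3 equiv), 11 (1 equiv), NiCl2·glyme (20 mol %), 2,6-bis(pyrazol-1-yl)pyridine (20 mol %), NaI, DMF, undivided cell, (+)Zn/(−)RVC, constant current, rt; 1 M HCl work-up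
Reagents that add atoms: none
Why: Cathodically generated low-valent nickel (tridentate N-ligand) transfers one electron to each N-acyloxyphthalimide, whose radical anion breaks its N–O bond and loses CO2 to give the primary 5-arylpentyl radical from 10 and the primary 9-arylnonyl radical from 11; successive capture of both radicals at nickel gives a dialkylnickel(III) species whose reductive elimination makes the C5–C6 CH2–CH2 bond, while the zinc anode delivers the two electrons. The closest known reaction type is the Ni-electrocatalytic doubly decarboxylative C(sp3)–C(sp3) cross-coupling of two redox-active esters, a reductive counterpart of mixed Kolbe electrolysis that is established for primary–primary pairs. No ring is closed and no stereocentre is created, so no mode of closure and no stereocontrol element are involved. The step needs cross- over homo-coupling: the two radicals are electronically alike, so this is secured by the threefold excess of the cheaper ester 10, which channels the limiting ester 11 into the mixed product, and by the unequal 5 + 9 split, which spaces the three conceivable chain lengths (C10, C14, C18) four CH2 groups apart so that they should separate by crystallisation or reversed-phase chromatography. It also needs chemoselectivity for the N–O bonds over the two electron-rich dimethoxybenzene rings, which is secured because the process is a net reduction near the ester reduction potential, whereas the anodic potential of a classical Kolbe electrolysis would oxidise these rings. Both radical centres sit on unbranched chains at least five carbons from a ring, so 1,5-hydrogen transfer from the benzylic CH2 and ipso or ortho cyclisation should be slow against capture by nickel.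

**Step 6**
Reactants: 12 1,14-bis(3,5-dimethoxyphenyl)tetradecane
Product: 13 bisnorstriatol, 5,5'-(tetradecane-1,14-diyl)bis(benzene-1,3-diol)
Conditions: BBr3 (6 equiv), CH2Cl2, −78 °C to rt; then H2O, 0 °C
Reagents that add atoms: none
Why: Lewis-acid-mediated aryl methyl ether cleavage (BBr3 demethylation) is the standard release of 5-alkylresorcinols from their dimethyl ethers and should remove all four methyl groups, since the saturated chain offers no competing site and no stereocentre is involved.

**Compound list**
1 | methyl hex-5-enoate | C=CCCCC(=O)OC | starting material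
2 | 1-bromo-3,5-dimethoxybenzene | COc1cc(Br)cc(OC)c1 | starting material
3 | methyl 6-(9-borabicyclo[3.3.1]nonan-9-yl)hexanoate | COC(=O)CCCCCB1C2CCCC1CCC2 | intermediate
4 | methyl 6-(3,5-dimethoxyphenyl)hexanoate | COC(=O)CCCCCc1cc(OC)cc(OC)c1 | intermediate
5 | 6-(3,5-dimethoxyphenyl)hexanoic acid | OC(=O)CCCCCc1cc(OC)cc(OC)c1 | intermediate
6 | methyl dec-9-enoate | C=CCCCCCCCC(=O)OC | starting material
7 | methyl 10-(9-borabicyclo[3.3.1]nonan-9-yl)decanoate | COC(=O)CCCCCCCCCB1C2CCCC1CCC2 | intermediate
8 | methyl 10-(3,5-dimethoxyphenyl)decanoate | COC(=O)CCCCCCCCCc1cc(OC)cc(OC)c1 | intermediate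
9 | 10-(3,5-dimethoxyphenyl)decanoic acid | OC(=O)CCCCCCCCCc1cc(OC)cc(OC)c1 | intermediate
10 | 1,3-dioxoisoindolin-2-yl 6-(3,5-dimethoxyphenyl)hexanoate | COc1cc(CCCCCC(=O)ON2C(=O)c3ccccc3C2=O)cc(OC)c1 | intermediate
11 | 1,3-dioxoisoindolin-2-yl 10-(3,5-dimethoxyphenyl)decanoate | COc1cc(CCCCCCCCCC(=O)ON2C(=O)c3ccccc3C2=O)cc(OC)c1 | intermediate
12 | 1,14-bis(3,5-dimethoxyphenyl)tetradecane | COc1cc(CCCCCCCCCCCCCCc2cc(OC)cc(OC)c2)cc(OC)c1 | intermediate
13 | bisnorstriatol, 5,5'-(tetradecane-1,14-diyl)bis(benzene-1,3-diol), achiral | Oc1cc(O)cc(CCCCCCCCCCCCCCc2cc(O)cc(O)c2)c1 | target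

**Total step count:** 6
**Longest linear sequence:** 4 steps (1 → 3 → 5 → 6, or 2 → 4 → 5 → 6)

**Steps most likely to fail**

*Step 5.* The two partners give electronically identical primary radicals. Statistical homocoupling, together with premature hydrogen abstraction or β-hydride elimination at nickel, may erode the cross-coupling and burden the separation.

The fallback is a polarity-differentiated decarboxylative Negishi alkyl–alkyl coupling. It sets out from 2 and 11 and comes back at 12. Magnesium insertion into 2 (Mg, LiCl, THF) would give 3,5-dimethoxyphenylmagnesium bromide F1. Li2CuCl4-catalysed alkylation of this with an excess of 1,5-dibromopentane gives 1-(5-bromopentyl)-3,5-dimethoxybenzene F2. A second magnesium insertion gives [5-(3,5-dimethoxyphenyl)pentyl]magnesium bromide F3, and transmetalation with ZnCl2 (0.5 equiv) gives bis[5-(3,5-dimethoxyphenyl)pentyl]zinc F4. This nucleophile is coupled with the redox-active ester 11 under NiCl2·glyme / 4,4'-di-tert-butyl-2,2'-bipyridine in THF–DMF at rt to give 12. One partner is now an organometallic and the other a radical precursor, so the pairing is no longer statistical.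

*Step 2.* Transfer of the long alkyl group from boron to an electron-rich arylpalladium may be slow, which allows protodeboronation and β-hydride elimination with chain-walking. Removal of boron residues from an amphiphilic acid may also be troublesome.

The fallback replaces the sp3 boron partner by an sp carbon. It sets out from 2 and comes back at 9. Copper-free Sonogashira coupling of 2 with commercial dec-9-ynoic acid (PdCl2(MeCN)2, XPhos, Cs2CO3, MeCN, 80 °C, then acidification) would give 10-(3,5-dimethoxyphenyl)dec-9-ynoic acid F5. Full hydrogenation of this (H2, Pd/C, EtOAc, rt) gives 9.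

*Step 1.* Early ester hydrolysis may turn the borane into a water-soluble carboxylate that couples sluggishly in the two-phase medium, alongside the protodeboronation named above.

The fallback avoids organoboron chemistry. It sets out from 2 and comes back at 5. Ni-catalysed reductive cross-electrophile coupling of 2 with commercial methyl 6-bromohexanoate (NiI2, 4,4'-dimethoxy-2,2'-bipyridine, NaI, pyridine, Zn dust, DMPU, 60 °C) would give the ester 4, this time isolated. A separate saponification (LiOH, THF/H2O, rt, then HCl) gives 5.

**Further compounds**
F1 | step 5 | 3,5-dimethoxyphenylmagnesium bromide | COc1cc([Mg]Br)cc(OC)c1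
F2 | step 5 | 1-(5-bromopentyl)-3,5-dimethoxybenzene | COc1cc(CCCCCBr)cc(OC)c1
F3 | step 5 | [5-(3,5-dimethoxyphenyl)pentyl]magnesium bromide | COc1cc(CCCCC[Mg]Br)cc(OC)c1
F4 | step 5 | bis[5-(3,5-dimethoxyphenyl)pentyl]zinc | COc1cc(CCCCC[Zn]CCCCCc2cc(OC)cc(OC)c2)cc(OC)c1
F5 | step 2 | 10-(3,5-dimethoxyphenyl)dec-9-ynoic acid | OC(=O)CCCCCCCC#Cc1cc(OC)cc(OC)c1
F0 | step 1 | none | none
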